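Labdane numbering is used: ring A is C1–C5/C10, ring B is C5–C10, ring C is O/C9/C11–C13, ring D is C13–C16/O.
Retrosynthetic cuts, in order: the ring D enol ether (C14=C15, O–C15) goes back to a C15 dimethyl acetal and a C16 silyl ether. The 6β-acetoxy-7-ketone goes back to a plain 6-ketone. Then C9–C10 (ring B), O–C9 (ring C), C11–C12 and C8–C9 are cut.
Enabling feature: C9 is the spiro atom of rings B and C. It carries the ring C oxygen and is bonded to quaternary C10, which lies β to C6. The C9–C10 bond can therefore form by adding an oxygen-stabilised C9 radical to a C5=C10 enone whose carbonyl is C6.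
Forward order: ring A is bought with β-damascone. The chain grows by C8–C9 conjugate alkynylation and C11–C12 acetylide/epoxide coupling. Ring C closes with gold, ring B by hydrogen-atom transfer, C6/C7 are then adjusted, and ring D closes last.
Stereochemistry: C8 comes from a chiral rhodium catalyst and C13 from a Sharpless epoxidation. C9, C10 and C5 are relayed from C8 (reinforced by C13) in the ring B closure. C6 comes from α-face hydride delivery.

Key step: step 12

Assumption: the facial sense of step 1 is taken from the quadrant model of rhodium complexes of C2-symmetric biaryl bisphosphines, in which the (S)-ligand turns (E)-crotonyl acceptors into (R)-β-substituted products. Both ligand antipodes are commercial.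
Assumption: the carbinol centres C6 (4, 5, 12, 13) and C7 (18–23) and the anomeric C15 (23–26) are drawn without configuration, because each is planarised later.

Step 1
Reactants: 1 β-damascone, (E)-1-(2,6,6-trimethylcyclohex-1-en-1-yl)but-2-en-1-one; 2 (triisopropylsilyl)acetylene
Product: 3 (3R)-3-methyl-5-(triisopropylsilyl)-1-(2,6,6-trimethylcyclohex-1-en-1-yl)pent-4-yn-1-one
Conditions: [Rh(OAc)(C2H4)2]2 (2.5 mol%), (S)-DTBM-SEGPHOS (5.5 mol%), 1,4-dioxane, 80 °C
Reagents that add atoms: none
Why: This is a rhodium-catalysed asymmetric conjugate alkynylation of a linear (E)-enone with a bulky silylacetylene, in which only the disubstituted C7=C8 bond inserts (the tetrasubstituted ring alkene is inert) and the chiral pocket delivers the alkynyl group to the Re face of C8, setting (8R).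

Step 2
Reactants: 3 (3R)-3-methyl-5-(triisopropylsilyl)-1-(2,6,6-trimethylcyclohex-1-en-1-yl)pent-4-yn-1-one
Product: 4 (3R)-3-methyl-5-(triisopropylsilyl)-1-(2,6,6-trimethylcyclohex-1-en-1-yl)pent-4-yn-1-ol (C6 epimers)
Conditions: LiAlH4, Et2O, 0 °C
Reagents that add atoms: none
Why: A 1,2-hydride reduction parks the enolisable C6 ketone as a carbinol, because the ketone would be deprotonated or attacked under the acetylide conditions of step 9; the new C6 centre forms without control and is erased in step 10.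

Step 3
Reactants: 4 (3R)-3-methyl-5-(triisopropylsilyl)-1-(2,6,6-trimethylcyclohex-1-en-1-yl)pent-4-yn-1-ol
Product: 5 (3R)-3-methyl-1-(2,6,6-trimethylcyclohex-1-en-1-yl)pent-4-yn-1-ol (C6 epimers)
Conditions: Bu4NF, THF, rt
Reagents that add atoms: none
Why: Fluoride-induced protodesilylation of the alkynylsilane frees the terminal alkyne (C11–H) and touches neither the alcohol nor C8.

Step 4
Reactants: 6 methyl 4,4-dimethoxybutanoate
Product: 7 4,4-dimethoxybutanal
Conditions: i-Bu2AlH (1.05 equiv), CH2Cl2, −78 °C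
Reagents that add atoms: none
Why: This is a partial ester reduction in which the tetrahedral aluminium hemiacetal persists at −78 °C and collapses to the aldehyde only on work-up, while the dimethyl acetal is inert to hydride.

Step 5
Reactants: 7 4,4-dimethoxybutanal
Product: 8 4,4-dimethoxy-2-methylidenebutanal
Conditions: 37% aq. CH2O, pyrrolidine (10 mol%), EtCO2H (10 mol%), i-PrOH, 45 °C
Reagents that add atoms: formaldehyde, C=O
Why: An amine/acid-catalysed Mannich condensation–elimination (organocatalytic α-methylenation of an aldehyde) installs C12 as the methylidene carbon under conditions mild enough for the acetal.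

Step 6
Reactants: 8 4,4-dimethoxy-2-methylidenebutanal
Product: 9 4,4-dimethoxy-2-methylidenebutan-1-ol
Conditions: i-Bu2AlH (1.1 equiv), CH2Cl2, −78 °C
Reagents that add atoms: none
Why: A clean 1,2-reduction of the enal gives the 2-substituted allylic alcohol needed for a hydroxyl-directed epoxidation, without conjugate reduction.

Step 7
Reactants: 9 4,4-dimethoxy-2-methylidenebutan-1-ol
Product: 10 [(2R)-2-(2,2-dimethoxyethyl)oxiran-2-yl]methanol
Conditions: Ti(OiPr)4 (10 mol%), D-(−)-DIPT (12 mol%), t-BuOOH, 4 Å MS, CH2Cl2, −20 °C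
Reagents that add atoms: tert-butyl hydroperoxide, CC(C)(C)OO
Why: In this Sharpless asymmetric epoxidation the allylic hydroxyl binds titanium and the D-(−)-tartrate directs the peroxide oxygen to the face giving the (R)-epoxy alcohol (L-(+)-tartrate is known to give (S)-2-alkylglycidols), which creates C13.

Step 8
Reactants: 10 [(2R)-2-(2,2-dimethoxyethyl)oxiran-2-yl]methanol
Product: 11 tert-butyl{[(2S)-2-(2,2-dimethoxyethyl)oxiran-2-yl]methoxy}dimethylsilane
Conditions: TBSCl, imidazole, CH2Cl2, 0 °C to rt
Reagents that add atoms: tert-butyldimethylsilyl chloride, CC(C)(C)[Si](C)(C)Cl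
Why: Imidazole-promoted silylation masks O16 and blocks Payne rearrangement in the next step; C13 is untouched and the descriptor changes only through the priority rules.

Step 9
Reactants: 5 (3R)-3-methyl-1-(2,6,6-trimethylcyclohex-1-en-1-yl)pent-4-yn-1-ol; 11 tert-butyl{[(2S)-2-(2,2-dimethoxyethyl)oxiran-2-yl]methoxy}dimethylsilane
Product: 13 (3R,7R)-3-{[(tert-butyldimethylsilyl)oxy]methyl}-1,1-dimethoxy-7-methyl-9-(2,6,6-trimethylcyclohex-1-en-1-yl)non-5-yne-3,9-diol (C6 epimers), via dilithium alkoxide-acetylide 12 (not isolated)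
Conditions: 5, n-BuLi (2 equiv per 5), THF, −78 °C; BF3·OEt2 (2 equiv per 5); 11, −78 °C
Reagents that add atoms: none
Why: In this Yamaguchi–Hirao alkynylation the BF3-activated 2,2-disubstituted epoxide is opened in SN2 fashion at its CH2 (C12), so the C13–O bond and its configuration are kept; the C6 alkoxide is a spectator and all BF3 is bound to anions at −78 °C, which spares the acetal.

Step 10
Reactants: 13 (3R,7R)-3-{[(tert-butyldimethylsilyl)oxy]methyl}-1,1-dimethoxy-7-methyl-9-(2,6,6-trimethylcyclohex-1-en-1-yl)non-5-yne-3,9-diol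
Product: 14 (3R,7R)-7-{[(tert-butyldimethylsilyl)oxy]methyl}-7-hydroxy-9,9-dimethoxy-3-methyl-1-(2,6,6-trimethylcyclohex-1-en-1-yl)non-4-yn-1-one
Conditions: DMP, pyridine, CH2Cl2, 0 °C to rt
Reagents that add atoms: none
Why: A Dess–Martin oxidation turns the secondary allylic carbinol into the cyclohexenyl ketone and merges the C6 epimers; the tertiary C13 alcohol cannot be oxidised and the pyridine buffer protects the acetal and silyl ether.

Step 11
Reactants: 14 (3R,7R)-7-{[(tert-butyldimethylsilyl)oxy]methyl}-7-hydroxy-9,9-dimethoxy-3-methyl-1-(2,6,6-trimethylcyclohex-1-en-1-yl)non-4-yn-1-one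
Product: 15 (3R)-3-[(2R)-2-{[(tert-butyldimethylsilyl)oxy]methyl}-2-(2,2-dimethoxyethyl)-2,3-dihydrofuran-5-yl]-1-(2,6,6-trimethylcyclohex-1-en-1-yl)butan-1-one
Conditions: Ph3PAuNTf2 (3 mol%), 4 Å MS, toluene, 0 °C to rt; Et3N quench, filtration through basic Al2O3
Reagents that add atoms: none
Why: This gold-catalysed 5-endo-dig cycloisomerisation of a homopropargylic alcohol (the 4-exo mode is strained) proceeds by anti-oxyauration at C9 and protodeauration at C11, closing ring C as the 5-substituted 2,3-dihydrofuran without touching C8 or C13, provided acid is excluded so the double bond cannot drift to C8=C9.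

Step 12
Reactants: 15 (3R)-3-[(2R)-2-{[(tert-butyldimethylsilyl)oxy]methyl}-2-(2,2-dimethoxyethyl)-2,3-dihydrofuran-5-yl]-1-(2,6,6-trimethylcyclohex-1-en-1-yl)butan-1-one
Product: 16 (13R)-16-(tert-butyldimethylsilyloxy)-15,15-dimethoxy-9α,13-epoxylabdan-6-one (5S,8R,9R,10S,13R)
Conditions: Fe(dibm)3 (dibm = 2,6-dimethylheptane-3,5-dionate; 30 mol%), PhSiH3 (3 equiv, slow addition), Na2HPO4 (2 equiv), EtOH (0.01 M), 60 °C; then K2CO3, MeOH, rt
Reagents that add atoms: none
Why: The iron hydride formed from Fe(dibm)3 and PhSiH3 hands a hydrogen atom to C11, the less substituted end of the electron-rich ring C enol ether, and ignores the twisted tetrasubstituted C5=C10 bond, so a nucleophilic tertiary α-oxy radical arises at C9 only. This radical adds to C10, the β-carbon of the cyclohexenyl ketone, in a 6-endo-trig closure of ring B (a polarity-matched Giese addition; 5-exo attack at acyl-bearing C5 is mismatched and would leave an unstabilised radical), after which the C5 α-keto radical is reduced by divalent iron to the enolate and protonated by ethanol. The closest known reaction type is the iron-catalysed reductive coupling of enol ether donor olefins with enone acceptors, which is known to join two fully substituted carbons and is used here intramolecularly. C10 and C9 are governed by C8: the C10 methyl is forced axial because C1 stays in the former alkene plane, the chair with an equatorial C8 methyl avoids a 1,3-diaxial methyl/methyl clash, and allylic-type strain places C11 beside the C8 hydrogen, so the ring C oxygen ends axial (9α) and C10 enters the ring C face anti to the CH2OTBS group on C13, making both controllers matched. C5 is set by enolate protonation and secured thermodynamically, because the K2CO3/MeOH treatment equilibrates any cis-fused ketone to the trans-decalone. The step needs donor-over-acceptor chemoselectivity and cyclisation faster than radical quenching or ethanolysis, which the enol ether's electron richness, the phosphate buffer, high dilution and slow silane addition are meant to secure.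

Step 13
Reactants: 16 (13R)-16-(tert-butyldimethylsilyloxy)-15,15-dimethoxy-9α,13-epoxylabdan-6-one
Product: 18 (13R)-16-(tert-butyldimethylsilyloxy)-7ξ-hydroxy-15,15-dimethoxy-9α,13-epoxylabdan-6-one, via potassium enolate 17 (not isolated)
Conditions: KN(SiMe3)2, THF, −78 °C; 2-(benzenesulfonyl)-3-phenyloxaziridine, −78 °C
Reagents that add atoms: 2-(benzenesulfonyl)-3-phenyloxaziridine, O=S(=O)(c1ccccc1)N1OC1c1ccccc1
Why: In this Davis oxidation kinetic deprotonation occurs at the C7 methylene because C5–H is buried between two quaternary carbons; the new C7 carbinol centre is of no consequence since it becomes a carbonyl in step 18.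

Step 14
Reactants: 18 (13R)-16-(tert-butyldimethylsilyloxy)-7ξ-hydroxy-15,15-dimethoxy-9α,13-epoxylabdan-6-one
Product: 19 (13R)-16-(tert-butyldimethylsilyloxy)-15,15-dimethoxy-7ξ-(triethylsilyloxy)-9α,13-epoxylabdan-6-one
Conditions: TESCl, imidazole, DMAP (cat.), DMF, rt
Reagents that add atoms: chlorotriethylsilane, CC[Si](Cl)(CC)CC
Why: Imidazole-promoted silylation with the chloride (a silyl triflate/lutidine pair would attack the dimethyl acetal) keeps O7 apart from O6 so that only O6 is acetylated later.

Step 15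
Reactants: 19 (13R)-16-(tert-butyldimethylsilyloxy)-15,15-dimethoxy-7ξ-(triethylsilyloxy)-9α,13-epoxylabdan-6-one
Product: 20 (13R)-16-(tert-butyldimethylsilyloxy)-15,15-dimethoxy-7ξ-(triethylsilyloxy)-9α,13-epoxylabdan-6β-ol
Conditions: LiAlH4, Et2O, −20 °C
Reagents that add atoms: none
Why: In this substrate-controlled hydride reduction the β face of C6 is screened by the axial C10 methyl and the 4β-methyl, so hydride arrives from the α face and the axial 6β-alcohol (6S) results, and the low temperature suppresses silyl migration.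

Step 16
Reactants: 20 (13R)-16-(tert-butyldimethylsilyloxy)-15,15-dimethoxy-7ξ-(triethylsilyloxy)-9α,13-epoxylabdan-6β-ol
Product: 21 (13R)-6β-acetoxy-16-(tert-butyldimethylsilyloxy)-15,15-dimethoxy-7ξ-(triethylsilyloxy)-9α,13-epoxylabdane
Conditions: Ac2O, DMAP, pyridine, 50 °C
Reagents that add atoms: acetic anhydride, CC(=O)OC(C)=O
Why: DMAP-catalysed acylation esterifies the only free hydroxyl, and gentle heating compensates for its axial, hindered position without affecting any stereocentre.

Step 17
Reactants: 21 (13R)-6β-acetoxy-16-(tert-butyldimethylsilyloxy)-15,15-dimethoxy-7ξ-(triethylsilyloxy)-9α,13-epoxylabdane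
Product: 23 (13R)-6β-acetoxy-15ξ-methoxy-9α,13:15,16-diepoxylabdan-7ξ-ol, via desilylated diol acetal 22 (not isolated)
Conditions: CSA (10 mol%), MeOH, 0 °C to rt
Reagents that add atoms: none
Why: Acid-catalysed methanolysis removes both silyl ethers, and the freed C16 hydroxyl then displaces one methoxy group at C15 (5-exo transacetalisation), closing ring D as its cyclic methyl acetal, while the hindered acetate and the tertiary ring C ether survive.

Step 18
Reactants: 23 (13R)-6β-acetoxy-15ξ-methoxy-9α,13:15,16-diepoxylabdan-7ξ-ol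
Product: 24 (13R)-6β-acetoxy-15ξ-methoxy-9α,13:15,16-diepoxylabdan-7-one
Conditions: DMP, pyridine, CH2Cl2, rt
Reagents that add atoms: none
Why: A Dess–Martin oxidation of the only free alcohol gives the C7 ketone under near-neutral conditions, where C8 (methyl already equatorial) and C6 (equatorial hydrogen poorly aligned for enolisation) keep their configuration.

Step 19
Reactants: 24 (13R)-6β-acetoxy-15ξ-methoxy-9α,13:15,16-diepoxylabdan-7-one
Product: 25 (13R)-6β-acetoxy-15ξ-hydroxy-9α,13:15,16-diepoxylabdan-7-one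
Conditions: AcOH–THF–H2O (2:2:1), rt
Reagents that add atoms: water, O
Why: Mild acetal hydrolysis exchanges the anomeric methoxy group for hydroxyl through the C15 oxocarbenium ion and stops at the five-membered lactol.

Step 20
Reactants: 25 (13R)-6β-acetoxy-15ξ-hydroxy-9α,13:15,16-diepoxylabdan-7-one
Product: 27 (13R)-6β-acetoxy-9α,13:15,16-diepoxylabd-14-en-7-one (5S,6S,8S,9R,10S,13R), via anomeric mesylate 26 (not isolated)
Conditions: MsCl (2 equiv), Et3N (8 equiv), CH2Cl2, −20 °C to 40 °C; chromatography on Et3N-deactivated SiO2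
Reagents that add atoms: none
Why: Lactol mesylation followed by amine-induced elimination (the lactol dehydration used for furanoid glycals) places the double bond at C14=C15, the only site with a β-hydrogen, and the permanently basic medium protects the product, whose ring C would otherwise open with aromatisation of ring D.

Compound list
1 | β-damascone, (E)-1-(2,6,6-trimethylcyclohex-1-en-1-yl)but-2-en-1-one | C/C=C/C(=O)C1=C(C)CCCC1(C)C | starting material
2 | (triisopropylsilyl)acetylene | C#C[Si](C(C)C)(C(C)C)C(C)C | starting material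
3 | (3R)-3-methyl-5-(triisopropylsilyl)-1-(2,6,6-trimethylcyclohex-1-en-1-yl)pent-4-yn-1-one | CC1=C(C(=O)C[C@@H](C)C#C[Si](C(C)C)(C(C)C)C(C)C)C(C)(C)CCC1 | intermediate
4 | (3R)-3-methyl-5-(triisopropylsilyl)-1-(2,6,6-trimethylcyclohex-1-en-1-yl)pent-4-yn-1-ol (C6 epimers) | CC1=C(C(O)C[C@@H](C)C#C[Si](C(C)C)(C(C)C)C(C)C)C(C)(C)CCC1 | intermediate
5 | (3R)-3-methyl-1-(2,6,6-trimethylcyclohex-1-en-1-yl)pent-4-yn-1-ol (C6 epimers) | CC1=C(C(O)C[C@@H](C)C#C)C(C)(C)CCC1 | intermediate
6 | methyl 4,4-dimethoxybutanoate | COC(=O)CCC(OC)OC | starting material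
7 | 4,4-dimethoxybutanal | O=CCCC(OC)OC | intermediate
8 | 4,4-dimethoxy-2-methylidenebutanal | C=C(C=O)CC(OC)OC | intermediate
9 | 4,4-dimethoxy-2-methylidenebutan-1-ol | C=C(CO)CC(OC)OC | intermediate
10 | [(2R)-2-(2,2-dimethoxyethyl)oxiran-2-yl]methanol | OC[C@]1(CC(OC)OC)CO1 | intermediate
11 | tert-butyl{[(2S)-2-(2,2-dimethoxyethyl)oxiran-2-yl]methoxy}dimethylsilane | CC(C)(C)[Si](C)(C)OC[C@]1(CC(OC)OC)CO1 | intermediate
12 | dilithium alkoxide-acetylide of 5 | CC1=C(C(O[Li])C[C@@H](C)C#C[Li])C(C)(C)CCC1 | intermediate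
13 | (3R,7R)-3-{[(tert-butyldimethylsilyl)oxy]methyl}-1,1-dimethoxy-7-methyl-9-(2,6,6-trimethylcyclohex-1-en-1-yl)non-5-yne-3,9-diol (C6 epimers) | CC1=C(C(O)C[C@@H](C)C#CC[C@](O)(CO[Si](C)(C)C(C)(C)C)CC(OC)OC)C(C)(C)CCC1 | intermediate
14 | (3R,7R)-7-{[(tert-butyldimethylsilyl)oxy]methyl}-7-hydroxy-9,9-dimethoxy-3-methyl-1-(2,6,6-trimethylcyclohex-1-en-1-yl)non-4-yn-1-one | CC1=C(C(=O)C[C@@H](C)C#CC[C@](O)(CO[Si](C)(C)C(C)(C)C)CC(OC)OC)C(C)(C)CCC1 | intermediate
15 | (3R)-3-[(2R)-2-{[(tert-butyldimethylsilyl)oxy]methyl}-2-(2,2-dimethoxyethyl)-2,3-dihydrofuran-5-yl]-1-(2,6,6-trimethylcyclohex-1-en-1-yl)butan-1-one | CC1=C(C(=O)C[C@@H](C)C2=CC[C@](CO[Si](C)(C)C(C)(C)C)(CC(OC)OC)O2)C(C)(C)CCC1 | intermediate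
16 | (13R)-16-(tert-butyldimethylsilyloxy)-15,15-dimethoxy-9α,13-epoxylabdan-6-one | O=C1C[C@@H](C)[C@]2(CC[C@](CO[Si](C)(C)C(C)(C)C)(CC(OC)OC)O2)[C@@]2(C)CCCC(C)(C)[C@H]12 | intermediate
17 | potassium C6–C7 enolate of 16 | [K]OC1=C[C@@H](C)[C@]2(CC[C@](CO[Si](C)(C)C(C)(C)C)(CC(OC)OC)O2)[C@@]2(C)CCCC(C)(C)[C@H]12 | intermediate
18 | (13R)-16-(tert-butyldimethylsilyloxy)-7ξ-hydroxy-15,15-dimethoxy-9α,13-epoxylabdan-6-one | O=C1C(O)[C@@H](C)[C@]2(CC[C@](CO[Si](C)(C)C(C)(C)C)(CC(OC)OC)O2)[C@@]2(C)CCCC(C)(C)[C@H]12 | intermediate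
19 | (13R)-16-(tert-butyldimethylsilyloxy)-15,15-dimethoxy-7ξ-(triethylsilyloxy)-9α,13-epoxylabdan-6-one | O=C1C(O[Si](CC)(CC)CC)[C@@H](C)[C@]2(CC[C@](CO[Si](C)(C)C(C)(C)C)(CC(OC)OC)O2)[C@@]2(C)CCCC(C)(C)[C@H]12 | intermediate
20 | (13R)-16-(tert-butyldimethylsilyloxy)-15,15-dimethoxy-7ξ-(triethylsilyloxy)-9α,13-epoxylabdan-6β-ol | O[C@@H]1C(O[Si](CC)(CC)CC)[C@@H](C)[C@]2(CC[C@](CO[Si](C)(C)C(C)(C)C)(CC(OC)OC)O2)[C@@]2(C)CCCC(C)(C)[C@H]12 | intermediate
21 | (13R)-6β-acetoxy-16-(tert-butyldimethylsilyloxy)-15,15-dimethoxy-7ξ-(triethylsilyloxy)-9α,13-epoxylabdane | CC(=O)O[C@@H]1C(O[Si](CC)(CC)CC)[C@@H](C)[C@]2(CC[C@](CO[Si](C)(C)C(C)(C)C)(CC(OC)OC)O2)[C@@]2(C)CCCC(C)(C)[C@H]12 | intermediate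
22 | (13R)-6β-acetoxy-15,15-dimethoxy-9α,13-epoxylabdane-7ξ,16-diol | CC(=O)O[C@@H]1C(O)[C@@H](C)[C@]2(CC[C@](CO)(CC(OC)OC)O2)[C@@]2(C)CCCC(C)(C)[C@H]12 | intermediate
23 | (13R)-6β-acetoxy-15ξ-methoxy-9α,13:15,16-diepoxylabdan-7ξ-ol | CC(=O)O[C@@H]1C(O)[C@@H](C)[C@]2(CC[C@]3(CC(OC)OC3)O2)[C@@]2(C)CCCC(C)(C)[C@H]12 | intermediate
24 | (13R)-6β-acetoxy-15ξ-methoxy-9α,13:15,16-diepoxylabdan-7-one | CC(=O)O[C@@H]1C(=O)[C@@H](C)[C@]2(CC[C@]3(CC(OC)OC3)O2)[C@@]2(C)CCCC(C)(C)[C@H]12 | intermediate
25 | (13R)-6β-acetoxy-15ξ-hydroxy-9α,13:15,16-diepoxylabdan-7-one | CC(=O)O[C@@H]1C(=O)[C@@H](C)[C@]2(CC[C@]3(CC(O)OC3)O2)[C@@]2(C)CCCC(C)(C)[C@H]12 | intermediate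
26 | (13R)-6β-acetoxy-15ξ-(methanesulfonyloxy)-9α,13:15,16-diepoxylabdan-7-one | CC(=O)O[C@@H]1C(=O)[C@@H](C)[C@]2(CC[C@]3(CC(OS(C)(=O)=O)OC3)O2)[C@@]2(C)CCCC(C)(C)[C@H]12 | intermediate
27 | (13R)-6β-acetoxy-9α,13:15,16-diepoxylabd-14-en-7-one (CNP0224709.1) | CC(=O)O[C@@H]1C(=O)[C@@H](C)[C@]2(CC[C@]3(C=COC3)O2)[C@@]2(C)CCCC(C)(C)[C@H]12 | target

Total step count: 20.
Longest linear sequence: 17 steps (6 to 27 through steps 4–20). The branch from 1 contributes 15.

Steps most likely to fail

Step 12.
- What may go wrong: the hindered C9 radical may be quenched before it reaches the twisted tetrasubstituted acceptor. Quenching could come from a second hydrogen transfer, an internal hydrogen shift from the acetal C–H, or ethanolysis of the enol ether before hydrogen-atom transfer.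
- Fallback: it sets out from 15. Benzeneselenol (cat. PPTS, CH2Cl2, −20 °C) adds across the enol ether in the Markovnikov sense to give the C9 phenylselanyl ketal F1.
- Slow syringe-pump addition of Bu3SnH/AIBN to F1 in refluxing benzene then regenerates the same C9 radical by selenium abstraction. The hydrogen donor stays scarce and no protic solvent is present. This tin-hydride Giese cyclisation, followed by K2CO3/MeOH equilibration at C5, comes back to the route at 16.

Step 11.
- What may go wrong: the C6 carbonyl oxygen may compete with the tertiary hydroxyl for the gold-activated alkyne. Traces of acid may also shift the enol ether double bond to C8=C9, with loss of the C8 configuration.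
- Fallback: it sets out from 13 and moves the cycloisomerisation to the alcohol oxidation level, where no carbonyl is present.
- Selective acetylation of the secondary hydroxyl (Ac2O, pyridine, DMAP cat., 0 °C) gives the C6 monoacetate F2. Gold-catalysed 5-endo-dig closure under the conditions of step 11 gives the acetoxy dihydrofuran F3.
- K2CO3/MeOH then gives the hydroxy dihydrofuran F4 under purely basic conditions. Pyridine-buffered Dess–Martin oxidation comes back to the route at 15.

Step 20.
- What may go wrong: ammonium salts or silica may trigger ionisation of the C13–O bond, with opening of ring C and aromatisation of ring D. The open hydroxy-aldehyde form of the lactol may also undergo β-elimination or O16 mesylation.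
- Fallback: it sets out from 24. Exchange of the anomeric methoxy group with benzeneselenol (cat. PPTS, CH2Cl2, 0 °C) gives the C15 phenylselanyl ether F5.
- Oxidation with H2O2 in CH2Cl2/pyridine at 0 °C gives the selenoxide F6. This undergoes syn elimination below room temperature in the presence of i-Pr2NH as a scavenger. The double bond thus forms without any leaving-group ionisation, and the route is rejoined at 27.

Further compounds
F1 | step 12 | (3R)-3-[(5R)-5-{[(tert-butyldimethylsilyl)oxy]methyl}-5-(2,2-dimethoxyethyl)-2-(phenylselanyl)oxolan-2-yl]-1-(2,6,6-trimethylcyclohex-1-en-1-yl)butan-1-one (C9 epimers) | CC1=C(C(=O)C[C@@H](C)C2([Se]c3ccccc3)CC[C@](CO[Si](C)(C)C(C)(C)C)(CC(OC)OC)O2)C(C)(C)CCC1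
F2 | step 11 | C6 monoacetate of 13 | CC1=C(C(OC(C)=O)C[C@@H](C)C#CC[C@](O)(CO[Si](C)(C)C(C)(C)C)CC(OC)OC)C(C)(C)CCC1
F3 | step 11 | C6 acetoxy analogue of 15 (acetoxy dihydrofuran) | CC1=C(C(OC(C)=O)C[C@@H](C)C2=CC[C@](CO[Si](C)(C)C(C)(C)C)(CC(OC)OC)O2)C(C)(C)CCC1
F4 | step 11 | C6 hydroxy analogue of 15 (hydroxy dihydrofuran) | CC1=C(C(O)C[C@@H](C)C2=CC[C@](CO[Si](C)(C)C(C)(C)C)(CC(OC)OC)O2)C(C)(C)CCC1
F5 | step 20 | (13R)-6β-acetoxy-15ξ-(phenylselanyl)-9α,13:15,16-diepoxylabdan-7-one | CC(=O)O[C@@H]1C(=O)[C@@H](C)[C@]2(CC[C@]3(CC([Se]c4ccccc4)OC3)O2)[C@@]2(C)CCCC(C)(C)[C@H]12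
F6 | step 20 | (13R)-6β-acetoxy-15ξ-(phenylseleninyl)-9α,13:15,16-diepoxylabdan-7-one | CC(=O)O[C@@H]1C(=O)[C@@H](C)[C@]2(CC[C@]3(CC([Se](=O)c4ccccc4)OC3)O2)[C@@]2(C)CCCC(C)(C)[C@H]12
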